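**Strategy**

The five-membered lactone (O1, C2 carbonyl, C3 methyl, C4 carboxyl, C5 chain-bearing stereocentre) is disconnected at C4–C5 and O1–C2. C4 stands in the β-position of the C2 acyl group and C5 carries the ring oxygen, the pattern left when a homoenolate adds to an aldehyde. A carbene-bound homoenolate of the enal tert-butyl (E)-3-methyl-4-oxobut-2-enoate therefore adds through its β-carbon to a C14 aldehyde and lactonises in the same operation, forming the ring, both bonds and the C5 configuration. The chain oxygen is carried as a TBS ether, so that the strong base of the later desaturation meets no acetate; acidic deprotection and acetylation complete the route.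

Key step: step 4

Remark on locants: explanations use lactone numbering (O1, C2 ring carbonyl, C3, C4, C5); compound names use furan locants, in which lactone C5, C4, C3 and C2 are C2, C3, C4 and C5.

The enantiomer of the triazolium salt is chosen to direct the homoenolate to the Si face of 3; the sense of induction is checked on the first run.

**Route**

Step 1
Reactants: 1 1,14-tetradecanediol
Product: 2 14-[(tert-butyldimethylsilyl)oxy]tetradecan-1-ol
Conditions: NaH (1.0 equiv), THF, rt; then TBSCl (1.0 equiv), rt
Reagents that add atoms: tert-butyldimethylsilyl chloride, CC(C)(C)[Si](C)(C)Cl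
Why: O-silylation (substitution at silicon) of the monosodium alkoxide of a symmetrical diol with one equivalent of silyl chloride should favour the mono-ether, from which unreacted diol and bis-ether are separable by chromatography; no stereocentre is involved.

Step 2
Reactants: 2 14-[(tert-butyldimethylsilyl)oxy]tetradecan-1-ol
Product: 3 14-[(tert-butyldimethylsilyl)oxy]tetradecanal
Conditions: PhI(OAc)2 (1.1 equiv), 2,2,6,6-tetramethylpiperidin-1-oxyl (TEMPO, 10 mol %), CH2Cl2, rt
Reagents that add atoms: none
Why: Nitroxyl-catalysed (oxoammonium) oxidation of a primary alcohol with PhI(OAc)2 as terminal oxidant should stop at the aldehyde in anhydrous CH2Cl2 and leave the silyl ether untouched.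

Step 3
Reactants: 4 tert-butyl 3-methylbut-2-enoate
Product: 5 tert-butyl (E)-3-methyl-4-oxobut-2-enoate
Conditions: SeO2 (1.2 equiv), 1,4-dioxane, 90 °C
Reagents that add atoms: selenium dioxide, O=[Se]=O
Why: Riley allylic oxidation (ene reaction, [2,3]-sigmatropic rearrangement, then oxidation of the allylic selenite) should convert one methyl group of the trisubstituted alkene into the formyl group and re-form the double bond with E geometry (formyl trans to the ester), under conditions that spare the tert-butyl ester.

Step 4
Reactants: 3 14-[(tert-butyldimethylsilyl)oxy]tetradecanal; 5 tert-butyl (E)-3-methyl-4-oxobut-2-enoate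
Product: 6 tert-butyl (2R,3R,4R)-2-{13-[(tert-butyldimethylsilyl)oxy]tridecyl}-4-methyl-5-oxotetrahydrofuran-3-carboxylate (chain and ester cis; ester and methyl trans)
Conditions: cis-2-mesityl-5a,10b-dihydro-4H,6H-indeno[2,1-b][1,2,4]triazolo[4,3-d][1,4]oxazin-2-ium chloride (10 mol %, the enantiomer giving (2R)-6 being chosen by trial), 1,8-diazabicyclo[5.4.0]undec-7-ene (DBU, 15 mol %), 4 Å molecular sieves, THF, 0 °C to rt, 5 added slowly to 3 (1.5 equiv)
Reagents that add atoms: none
Why: Proposed new method: the carbene adds to the formyl group of 5 and proton transfer gives the extended Breslow intermediate, an ester-stabilised homoenolate whose β-carbon (lactone C4) attacks the carbonyl carbon of 3 to form C4–C5, after which the azolium enol tautomerises to the acyl azolium and the C5 alkoxide is acylated to form O1–C2 and release the carbene; the closest known reaction type is the carbene-catalysed homoenolate annulation of enals with aryl aldehydes or activated ketones to γ-butyrolactones, not yet shown for an α-branched enal and an unactivated aliphatic aldehyde at high enantioselectivity. The single ring closes by 5-exo-trig acyl substitution of the alkoxide on the acyl azolium. C5 is set under catalyst control, the indane-fused triazolium blocking one face of the homoenolate so that the Si face of the aldehyde is attacked and the R configuration results. C4 follows from the aldol-type transition state (ester cis to the chain expected) and C3 from protonation of the azolium enol anti to the ester, and since both centres are removed in step 5 their epimers are carried on together. The step needs homoenolate instead of acyl-anion reactivity and cross- instead of self-annulation: the N-mesityl group favours irreversible carbene addition to the enal and reaction at the β-carbon, the β-ester stabilises the homoenolate, the α-methyl group and conjugation make the formyl group of 5 a weaker electrophile than that of 3, and slow addition of 5 to an excess of 3 keeps benzoin, Stetter and enal-dimer pathways down.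

Step 5
Reactants: 6 tert-butyl (2R,3R,4R)-2-{13-[(tert-butyldimethylsilyl)oxy]tridecyl}-4-methyl-5-oxotetrahydrofuran-3-carboxylate
Product: 9 tert-butyl (2R)-2-{13-[(tert-butyldimethylsilyl)oxy]tridecyl}-4-methyl-5-oxo-2,5-dihydrofuran-3-carboxylate, via α-phenylselanyl lactone 7 (not isolated), via selenoxide 8 (not isolated)
Conditions: LiN(SiMe3)2 (1.1 equiv), THF, −78 °C; PhSeBr (1.2 equiv), −78 °C; then AcOH, 30 % aq. H2O2, 0 °C to rt
Reagents that add atoms: none
Why: The amide base should remove the lactone α-proton at C3 (more acidic than the C4–H next to the tert-butyl ester), PhSeBr should selenenylate the enolate anti to the C4 ester, and oxidation should trigger selenoxide syn-elimination toward the C4–H that is cis to selenium (enolate selenenylation/selenoxide elimination), so that C3 and C4 lose their configuration while C5 is untouched.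

Step 6
Reactants: 9 tert-butyl (2R)-2-{13-[(tert-butyldimethylsilyl)oxy]tridecyl}-4-methyl-5-oxo-2,5-dihydrofuran-3-carboxylate
Product: 10 (2R)-2-(13-hydroxytridecyl)-4-methyl-5-oxo-2,5-dihydrofuran-3-carboxylic acid
Conditions: CF3CO2H/CH2Cl2/H2O (10:10:1), 0 °C to rt
Reagents that add atoms: none
Why: Acidolysis should cleave the tert-butyl ester by alkyl–oxygen fission (loss of isobutene) and hydrolyse the primary silyl ether in the same operation, while the butenolide and its C5 centre, which is sensitive to base but not to acid, are unaffected.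

Step 7
Reactants: 10 (2R)-2-(13-hydroxytridecyl)-4-methyl-5-oxo-2,5-dihydrofuran-3-carboxylic acid
Product: 11 (2R)-2-(13-acetoxytridecyl)-4-methyl-5-oxo-2,5-dihydrofuran-3-carboxylic acid (CNP0365369.1)
Conditions: Ac2O (2 equiv), pyridine, CH2Cl2, 0 °C to rt; aqueous work-up
Reagents that add atoms: acetic anhydride, CC(=O)OC(C)=O
Why: Pyridine-mediated acetylation (nucleophilic acyl substitution on the anhydride) should esterify the unhindered primary alcohol, the conjugated carboxyl group is returned as the free acid by the aqueous work-up, and pyridine is too weak a base to remove the C5 proton.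

**Compound list**

1 | 1,14-tetradecanediol | OCCCCCCCCCCCCCCO | starting material
2 | 14-[(tert-butyldimethylsilyl)oxy]tetradecan-1-ol | CC(C)(C)[Si](C)(C)OCCCCCCCCCCCCCCO | intermediate
3 | 14-[(tert-butyldimethylsilyl)oxy]tetradecanal | CC(C)(C)[Si](C)(C)OCCCCCCCCCCCCCC=O | intermediate
4 | tert-butyl 3-methylbut-2-enoate | CC(C)=CC(=O)OC(C)(C)C | starting material
5 | tert-butyl (E)-3-methyl-4-oxobut-2-enoate | O=C/C(C)=C/C(=O)OC(C)(C)C | intermediate
6 | tert-butyl (2R,3R,4R)-2-{13-[(tert-butyldimethylsilyl)oxy]tridecyl}-4-methyl-5-oxotetrahydrofuran-3-carboxylate | CC(C)(C)[Si](C)(C)OCCCCCCCCCCCCC[C@H]1OC(=O)[C@H](C)[C@H]1C(=O)OC(C)(C)C | intermediate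
7 | tert-butyl (2R,3R,4R)-2-{13-[(tert-butyldimethylsilyl)oxy]tridecyl}-4-methyl-5-oxo-4-(phenylselanyl)tetrahydrofuran-3-carboxylate (PhSe trans to the ester) | CC(C)(C)[Si](C)(C)OCCCCCCCCCCCCC[C@H]1OC(=O)[C@](C)([Se]c2ccccc2)[C@H]1C(=O)OC(C)(C)C | intermediate (not isolated)
8 | tert-butyl (2R,3R,4R)-2-{13-[(tert-butyldimethylsilyl)oxy]tridecyl}-4-methyl-5-oxo-4-(phenylseleninyl)tetrahydrofuran-3-carboxylate (mixture at selenium) | CC(C)(C)[Si](C)(C)OCCCCCCCCCCCCC[C@H]1OC(=O)[C@](C)([Se](=O)c2ccccc2)[C@H]1C(=O)OC(C)(C)C | intermediate (not isolated)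
9 | tert-butyl (2R)-2-{13-[(tert-butyldimethylsilyl)oxy]tridecyl}-4-methyl-5-oxo-2,5-dihydrofuran-3-carboxylate | CC(C)(C)[Si](C)(C)OCCCCCCCCCCCCC[C@H]1OC(=O)C(C)=C1C(=O)OC(C)(C)C | intermediate
10 | (2R)-2-(13-hydroxytridecyl)-4-methyl-5-oxo-2,5-dihydrofuran-3-carboxylic acid | OCCCCCCCCCCCCC[C@H]1OC(=O)C(C)=C1C(=O)O | intermediate
11 | (2R)-2-(13-acetoxytridecyl)-4-methyl-5-oxo-2,5-dihydrofuran-3-carboxylic acid | CC(=O)OCCCCCCCCCCCCC[C@H]1OC(=O)C(C)=C1C(=O)O | target

**Step count**

Total steps: 7. Longest linear sequence: 6 steps (1 → 2 → 3 → 6 → 9 → 10 → 11; steps 1, 2, 4, 5, 6, 7).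

**Steps most likely to fail**

Step 4. The annulation may fail in four ways: slow formation of the Breslow intermediate at the α-branched enal, carbene attack on the aliphatic aldehyde (benzoin or Stetter reactivity), base-induced self-aldol of 3, or weak facial discrimination at C5. The fallback sets the carbinol centre by an auxiliary-controlled aldol reaction and uses established chemistry only. It sets out from 3.
- (4S)-4-Benzyl-1,3-oxazolidin-2-one is N-acylated (n-BuLi, methyl 4-chloro-4-oxobutanoate, THF, −78 °C) to methyl 4-[(4S)-4-benzyl-2-oxo-1,3-oxazolidin-3-yl]-4-oxobutanoate F1.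
- Its dibutylboron enolate (Bu2BOTf, iPr2NEt, CH2Cl2, −78 to 0 °C) should add to 3 in an Evans syn-aldol reaction to give the (3S,4R)-hydroxy imide F2.
- F2 lactonises onto its methyl ester (pyridinium p-toluenesulfonate, CH2Cl2) to the trans-lactone imide F3.
- LiOH/H2O2 (THF/H2O, 0 °C, acidic work-up) removes the auxiliary and gives the silyl-protected paraconic acid F4.
- Carboxylation at the lactone α-carbon with methoxymagnesium methyl carbonate (DMF, 130 °C) gives the diacid F5.
- With aqueous formaldehyde and N-methylaniline (AcOH, NaOAc, rt) F5 undergoes decarboxylative methylenation to the α-methylene acid F6.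
- Aqueous CF3CO2H removes the silyl group to give the α-methylene hydroxy acid F7.
- Et3N (CH2Cl2, rt) moves the exocyclic double bond into the ring and delivers 10, where the route is rejoined before step 7.

Step 5. Deprotonation may stray to C4, followed by β-elimination of the ring oxygen (ring opening and loss of the C5 configuration). The selenoxide may also eliminate toward the methyl group; a double bond formed there can be moved into the ring with catalytic Et3N, at the price of possible proton exchange at C5 on long exposure. The fallback first unmasks the carboxyl group so that a carboxylate shields C4. It sets out from 6.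
- Me3SiOTf/2,6-lutidine (CH2Cl2, 0 °C; aqueous work-up) cleaves the tert-butyl ester selectively to the silyl-protected saturated acid F8.
- The dianion of F8 (LiN(SiMe3)2, 2.2 equiv, THF, −78 °C) is selenenylated with PhSeBr to the seleno acid F9.
- H2O2 (AcOH, 0 °C) oxidises F9 to the selenoxide acid F10, which eliminates to the silyl-protected butenolide acid F11.
- Aqueous CF3CO2H removes the silyl group and delivers 10, where the route is rejoined before step 7.

Step 3. The allylic oxidation may stall, run on to the carboxylic acid, erode the E geometry, or cost part of the tert-butyl group through the acidity of the selenium by-products. The fallback assembles the enal by olefination. It sets out from 4.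
- Ozonolysis (O3, CH2Cl2, −78 °C; Me2S) gives tert-butyl glyoxylate F12.
- Wittig reaction of crude F12 with the stabilised ylide 2-(triphenylphosphoranylidene)propanal (CH2Cl2, rt) should give 5 with E geometry, where the route is rejoined before step 4.

**Further compounds**

F1 | step 4 | methyl 4-[(4S)-4-benzyl-2-oxo-1,3-oxazolidin-3-yl]-4-oxobutanoate | COC(=O)CCC(=O)N1[C@@H](Cc2ccccc2)COC1=O
F2 | step 4 | methyl (3S,4R)-3-{[(4S)-4-benzyl-2-oxo-1,3-oxazolidin-3-yl]carbonyl}-17-[(tert-butyldimethylsilyl)oxy]-4-hydroxyheptadecanoate | COC(=O)C[C@H](C(=O)N1[C@@H](Cc2ccccc2)COC1=O)[C@H](O)CCCCCCCCCCCCCO[Si](C)(C)C(C)(C)C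
F3 | step 4 | (4S)-4-benzyl-3-{[(2R,3S)-2-{13-[(tert-butyldimethylsilyl)oxy]tridecyl}-5-oxotetrahydrofuran-3-yl]carbonyl}-1,3-oxazolidin-2-one | O=C1C[C@H](C(=O)N2[C@@H](Cc3ccccc3)COC2=O)[C@@H](CCCCCCCCCCCCCO[Si](C)(C)C(C)(C)C)O1
F4 | step 4 | (2R,3S)-2-{13-[(tert-butyldimethylsilyl)oxy]tridecyl}-5-oxotetrahydrofuran-3-carboxylic acid | O=C1C[C@H](C(=O)O)[C@@H](CCCCCCCCCCCCCO[Si](C)(C)C(C)(C)C)O1
F5 | step 4 | (2R,3S)-2-{13-[(tert-butyldimethylsilyl)oxy]tridecyl}-5-oxotetrahydrofuran-3,4-dicarboxylic acid (C4 unassigned) | O=C1C(C(=O)O)[C@H](C(=O)O)[C@@H](CCCCCCCCCCCCCO[Si](C)(C)C(C)(C)C)O1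
F6 | step 4 | (2R,3S)-2-{13-[(tert-butyldimethylsilyl)oxy]tridecyl}-4-methylidene-5-oxotetrahydrofuran-3-carboxylic acid | O=C1C(=C)[C@H](C(=O)O)[C@@H](CCCCCCCCCCCCCO[Si](C)(C)C(C)(C)C)O1
F7 | step 4 | (2R,3S)-2-(13-hydroxytridecyl)-4-methylidene-5-oxotetrahydrofuran-3-carboxylic acid | O=C1C(=C)[C@H](C(=O)O)[C@@H](CCCCCCCCCCCCCO)O1
F8 | step 5 | (2R,3R,4R)-2-{13-[(tert-butyldimethylsilyl)oxy]tridecyl}-4-methyl-5-oxotetrahydrofuran-3-carboxylic acid | CC(C)(C)[Si](C)(C)OCCCCCCCCCCCCC[C@H]1OC(=O)[C@H](C)[C@H]1C(=O)O
F9 | step 5 | (2R,3R,4R)-2-{13-[(tert-butyldimethylsilyl)oxy]tridecyl}-4-methyl-5-oxo-4-(phenylselanyl)tetrahydrofuran-3-carboxylic acid | CC(C)(C)[Si](C)(C)OCCCCCCCCCCCCC[C@H]1OC(=O)[C@](C)([Se]c2ccccc2)[C@H]1C(=O)O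
F10 | step 5 | (2R,3R,4R)-2-{13-[(tert-butyldimethylsilyl)oxy]tridecyl}-4-methyl-5-oxo-4-(phenylseleninyl)tetrahydrofuran-3-carboxylic acid (mixture at selenium) | CC(C)(C)[Si](C)(C)OCCCCCCCCCCCCC[C@H]1OC(=O)[C@](C)([Se](=O)c2ccccc2)[C@H]1C(=O)O
F11 | step 5 | (2R)-2-{13-[(tert-butyldimethylsilyl)oxy]tridecyl}-4-methyl-5-oxo-2,5-dihydrofuran-3-carboxylic acid | CC(C)(C)[Si](C)(C)OCCCCCCCCCCCCC[C@H]1OC(=O)C(C)=C1C(=O)O
F12 | step 3 | tert-butyl glyoxylate (tert-butyl 2-oxoacetate) | O=CC(=O)OC(C)(C)C
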